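**Retrosynthetic overview** (ring numbered as in the target: C1 bears CH3, C2 is the alkene CH, C3 bears the C20 chain, C4 the isopropenyl group)
1. Target ⇒ ring acid with CO2H at C4: the last step is a decarboxylative isopropenylation in which the new group enters trans to the C3 substituent; the chain end is attached before that by tosylate/Grignard coupling.
2. C1=C2 alkene ⇒ enol triflate ⇒ 2-methylcyclohex-2-enone (conjugate hydride addition, triflation, formate reduction).
3. Quaternary carbon and C3 ⇒ Carroll rearrangement of a (2Z,6E)-farnesyl β-keto ester; the C4 ester steers both centres and the C3 carboxyl leaves as CO2.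
4. β-Keto diester ⇒ oxidation of the Diels–Alder adduct of dimethyl fumarate and a 1-silyloxy-2-methylbutadiene; this cycloaddition forms the only ring, making C2–C3 and C4–C5 together.
5. Enabling feature: ring atoms C2–C1(CH3)–C6–C5 are a 2-methylbutadiene once C2 carries oxygen (C2 is the later alkene CH), and C3–C4, each with one carbon substituent in a trans relationship, are a fumarate unit whose twofold symmetry removes the regiochemical question.

Key step: step 3

Assumption: the catalyst enantiomers given in steps 2 and 3 are those expected from the accepted facial models of these catalyst families; if a model should not hold, the mirror-image catalyst is used and nothing else changes.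

**Step 1**
Reactants: 1 (2E)-2-methylbut-2-enal
Product: 2 tert-butyl(dimethyl){[(1E)-2-methylbuta-1,3-dien-1-yl]oxy}silane
Conditions: t-BuMe2SiOTf, Et3N, Et2O, 0 → 20 °C
Reagents that add atoms: tert-butyldimethylsilyl trifluoromethanesulfonate, CC(C)(C)[Si](C)(C)OS(=O)(=O)C(F)(F)F
Why: Soft enolisation of the enal at its γ-methyl group (silyl dienol ether formation) should give the 1-silyloxy diene, the s-trans enal leading to the (1E) isomer.

**Step 2**
Reactants: 3 (2E)-1,4-dibromobut-2-ene
Product: 4 (3R)-4-bromo-3-methylbut-1-ene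
Conditions: MeMgBr, CuBr·SMe2 (1 mol%), (S,S)-Taniaphos (1.2 mol%), CH2Cl2, −75 °C
Reagents that add atoms: methylmagnesium bromide, C[Mg]Br
Why: Copper-catalysed asymmetric allylic alkylation in which the methyl group is delivered SN2′ and the chiral ferrocenyl diphosphine on copper selects the enantiotopic alkene face, which sets the (R) centre while the second bromide remains as the handle.

**Step 3**
Reactants: 2 tert-butyl(dimethyl){[(1E)-2-methylbuta-1,3-dien-1-yl]oxy}silane; 5 dimethyl (2E)-but-2-enedioate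
Product: 7 dimethyl (1R,2S,3S)-3-hydroxy-4-methylcyclohex-4-ene-1,2-dicarboxylate, via silyl ether cycloadduct 6 (not isolated)
Conditions: (R)-B-(o-tolyl)-diphenylprolinol oxazaborolidine (20 mol%), HN(SO2CF3)2 (20 mol%), CH2Cl2, −40 °C; then HF·pyridine, THF, 0 °C
Reagents that add atoms: none
Why: A concerted, asynchronous [4π+2π] cycloaddition takes place between the s-cis siloxydiene, whose HOMO is raised by the oxygen at its terminus, and the fumarate activated by coordination of one ester carbonyl to the chiral cationic boron Lewis acid. The closest known reaction type is the oxazaborolidinium-catalysed Diels–Alder reaction of fumarate esters and of silyloxydienes. The six-membered carbocycle is closed by suprafacial addition at both components, so that C2–C3 and C4–C5 (target numbering) form in one step. The two carboxyl-bearing centres come out trans because the (E) geometry of the fumarate is conserved, their absolute configuration is set by the catalyst, which shields one face of the bound dienophile, and the silyloxy centre follows the endo rule but is oxidised away in step 4. The step needs only facial selectivity, because the twofold symmetry of the dienophile makes the opposed directing effects of the 1-silyloxy and 2-methyl groups of the diene irrelevant. Fluoride cleavage of the silyl ether then gives the allylic alcohol that is isolated.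

**Step 4**
Reactants: 7 dimethyl (1R,2S,3S)-3-hydroxy-4-methylcyclohex-4-ene-1,2-dicarboxylate
Product: 8 dimethyl (1R)-4-methyl-3-oxocyclohex-4-ene-1,2-dicarboxylate (C-2 epimers, partly enolised)
Conditions: DMP [1,1,1-tris(acetyloxy)-1,1-dihydro-1,2-benziodoxol-3(1H)-one], CH2Cl2, 0 → 20 °C
Reagents that add atoms: none
Why: Periodinane oxidation of the allylic secondary alcohol under neutral conditions should give the enone, which turns the neighbouring ester into a β-keto ester (its centre becomes labile, which no longer matters) and so differentiates the two ester groups.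

**Step 5**
Reactants: 8 dimethyl (1R)-4-methyl-3-oxocyclohex-4-ene-1,2-dicarboxylate; 9 (2Z,6E)-3,7,11-trimethyldodeca-2,6,10-trien-1-ol
Product: 12 methyl (1R,6S)-4-methyl-5-oxo-6-[(3R,6E)-3,7,11-trimethyldodeca-1,6,10-trien-3-yl]cyclohex-3-ene-1-carboxylate, via farnesyl keto ester 10 (not isolated), via keto acid 11 (not isolated)
Conditions: 9 (1.3 equiv), 1,2-dichlorobenzene, 130 °C (MeOH removed in an N2 stream), then 175 °C
Reagents that add atoms: none
Why: Carroll rearrangement: ester exchange through the acylketene gives the farnesyl β-keto ester, whose hydrogen-bonded ester enol undergoes a chair [3,3] shift on the face of C3 opposite the C4 ester (held pseudoaxial by allylic strain), so that the (2Z) alkene geometry fixes the (R) quaternary centre, and loss of CO2 followed by ketonisation anti to the same ester should set the C3–H centre.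

**Step 6**
Reactants: 12 methyl (1R,6S)-4-methyl-5-oxo-6-[(3R,6E)-3,7,11-trimethyldodeca-1,6,10-trien-3-yl]cyclohex-3-ene-1-carboxylate
Product: 14 methyl (1R,2S)-4-methyl-3-[(trifluoromethanesulfonyl)oxy]-2-[(3R,6E)-3,7,11-trimethyldodeca-1,6,10-trien-3-yl]cyclohex-3-ene-1-carboxylate, via lithium enolate 13 (not isolated)
Conditions: LiBH(s-Bu)3, THF, −78 °C; then N-(5-chloropyridin-2-yl)bis(trifluoromethanesulfonimide), −78 → 0 °C
Reagents that add atoms: N-(5-chloropyridin-2-yl)bis(trifluoromethanesulfonimide), FC(F)(F)S(=O)(=O)N(c1ccc(Cl)cn1)S(=O)(=O)C(F)(F)F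
Why: Conjugate hydride addition to the β-unsubstituted enone gives the tetrasubstituted enolate regiospecifically, and O-sulfonylation traps it (1,4-reduction/enolate triflation) without touching the C3–H centre.

**Step 7**
Reactants: 14 methyl (1R,2S)-4-methyl-3-[(trifluoromethanesulfonyl)oxy]-2-[(3R,6E)-3,7,11-trimethyldodeca-1,6,10-trien-3-yl]cyclohex-3-ene-1-carboxylate
Product: 15 methyl (1R,2S)-4-methyl-2-[(3R,6E)-3,7,11-trimethyldodeca-1,6,10-trien-3-yl]cyclohex-3-ene-1-carboxylate
Conditions: Pd(OAc)2 (5 mol%), PPh3 (10 mol%), HCO2H, n-Bu3N, DMF, 60 °C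
Reagents that add atoms: none
Why: Palladium-catalysed formate reduction of the enol triflate (oxidative addition, decarboxylation of formate to the palladium hydride, reductive elimination) should replace OTf by H and leave the double bond fixed at C1=C2.

**Step 8**
Reactants: 15 methyl (1R,2S)-4-methyl-2-[(3R,6E)-3,7,11-trimethyldodeca-1,6,10-trien-3-yl]cyclohex-3-ene-1-carboxylate
Product: 17 methyl (1R,2S)-2-[(3R,6E)-1-hydroxy-3,7,11-trimethyldodeca-6,10-dien-3-yl]-4-methylcyclohex-3-ene-1-carboxylate, via alkylborane 16 (not isolated)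
Conditions: 9-BBN, THF, 0 → 40 °C; then NaBO3·4H2O, THF/H2O, 20 °C
Reagents that add atoms: sodium perborate tetrahydrate, [Na+].[O-]OB=O.O.O.O.O
Why: Hydroboration–oxidation: 9-BBN should add anti-Markovnikov to the only monosubstituted alkene (the trisubstituted alkenes and the ester are left), and the mild perborate oxidation gives the primary alcohol.

**Step 9**
Reactants: 17 methyl (1R,2S)-2-[(3R,6E)-1-hydroxy-3,7,11-trimethyldodeca-6,10-dien-3-yl]-4-methylcyclohex-3-ene-1-carboxylate
Product: 18 methyl (1R,2S)-4-methyl-2-[(3R,6E)-3,7,11-trimethyl-1-(tosyloxy)dodeca-6,10-dien-3-yl]cyclohex-3-ene-1-carboxylate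
Conditions: TsCl, pyridine, CH2Cl2, 0 °C
Reagents that add atoms: 4-methylbenzenesulfonyl chloride, Cc1ccc(cc1)S(Cl)(=O)=O
Why: Standard sulfonylation of the unhindered primary alcohol.

**Step 10**
Reactants: 18 methyl (1R,2S)-4-methyl-2-[(3R,6E)-3,7,11-trimethyl-1-(tosyloxy)dodeca-6,10-dien-3-yl]cyclohex-3-ene-1-carboxylate; 4 (3R)-4-bromo-3-methylbut-1-ene
Product: 20 methyl (1R,2S)-4-methyl-2-[(3S,7S,10E)-3,7,11,15-tetramethylhexadeca-1,10,14-trien-7-yl]cyclohex-3-ene-1-carboxylate, via Grignard reagent 19 (not isolated)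
Conditions: 4, Mg, THF, 20 °C; then 18, Li2CuCl4 (5 mol%), NMP, THF, −20 → 0 °C
Reagents that add atoms: none
Why: Copper-catalysed sp3–sp3 coupling of a primary tosylate with a primary alkyl Grignard reagent, in which the stereocentre of the Grignard reagent is β to magnesium and not involved and the hindered methyl ester is expected to survive at low temperature.

**Step 11**
Reactants: 20 methyl (1R,2S)-4-methyl-2-[(3S,7S,10E)-3,7,11,15-tetramethylhexadeca-1,10,14-trien-7-yl]cyclohex-3-ene-1-carboxylate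
Product: 21 (1R,2S)-4-methyl-2-[(3S,7S,10E)-3,7,11,15-tetramethylhexadeca-1,10,14-trien-7-yl]cyclohex-3-ene-1-carboxylic acid
Conditions: LiOH·H2O, THF/MeOH/H2O, 50 °C; then 1 M HCl
Reagents that add atoms: lithium hydroxide, [Li+].[OH-]
Why: Saponification of the methyl ester, where any epimerisation next to the carboxyl group is harmless because this carbon becomes a radical in the next step.

**Step 12**
Reactants: 21 (1R,2S)-4-methyl-2-[(3S,7S,10E)-3,7,11,15-tetramethylhexadeca-1,10,14-trien-7-yl]cyclohex-3-ene-1-carboxylic acid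
Product: 23 (3S,4S)-1-methyl-4-(prop-1-en-2-yl)-3-[(3S,7S,10E)-3,7,11,15-tetramethylhexadeca-1,10,14-trien-7-yl]cyclohex-1-ene, via redox-active ester 22 (not isolated)
Conditions: N-hydroxyphthalimide, DIC, DMAP (cat.), CH2Cl2, 20 °C; then NiCl2·DME (10 mol%), 2,2′-bipyridine (20 mol%), isopropenylzinc bromide, THF/DMF, 20 °C
Reagents that add atoms: isopropenylzinc bromide, C=C(C)[Zn]Br
Why: Nickel-catalysed decarboxylative alkenylation (Negishi-type coupling of an N-acyloxyphthalimide): single-electron reduction releases CO2 and a secondary C4 radical, which nickel captures and couples with the isopropenyl group on the face opposite the bulky C3 substituent, which should set the trans (3S,4S) relationship.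

**Compound list**
1 | (2E)-2-methylbut-2-enal | C/C=C(\C)C=O | starting material
2 | tert-butyl(dimethyl){[(1E)-2-methylbuta-1,3-dien-1-yl]oxy}silane | C=C/C(C)=C/O[Si](C)(C)C(C)(C)C | intermediate
3 | (2E)-1,4-dibromobut-2-ene | BrC/C=C/CBr | starting material
4 | (3R)-4-bromo-3-methylbut-1-ene | BrC[C@H](C)C=C | intermediate
5 | dimethyl (2E)-but-2-enedioate (dimethyl fumarate) | COC(=O)/C=C/C(=O)OC | starting material
6 | dimethyl (1R,2S,3S)-3-{[tert-butyl(dimethyl)silyl]oxy}-4-methylcyclohex-4-ene-1,2-dicarboxylate | COC(=O)[C@@H]1CC=C(C)[C@@H](O[Si](C)(C)C(C)(C)C)[C@H]1C(=O)OC | intermediate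
7 | dimethyl (1R,2S,3S)-3-hydroxy-4-methylcyclohex-4-ene-1,2-dicarboxylate | COC(=O)[C@@H]1CC=C(C)[C@@H](O)[C@H]1C(=O)OC | intermediate
8 | dimethyl (1R)-4-methyl-3-oxocyclohex-4-ene-1,2-dicarboxylate (C-2 epimers, partly enolised) | COC(=O)[C@@H]1CC=C(C)C(=O)C1C(=O)OC | intermediate
9 | (2Z,6E)-3,7,11-trimethyldodeca-2,6,10-trien-1-ol [(2Z,6E)-farnesol] | OC/C=C(/C)CC/C=C(\C)CCC=C(C)C | starting material
10 | 1-methyl 2-[(2Z,6E)-3,7,11-trimethyldodeca-2,6,10-trien-1-yl] (1R)-4-methyl-3-oxocyclohex-4-ene-1,2-dicarboxylate (C-2 epimers) | COC(=O)[C@@H]1CC=C(C)C(=O)C1C(=O)OC/C=C(/C)CC/C=C(\C)CCC=C(C)C | intermediate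
11 | (1S,6R)-6-(methoxycarbonyl)-3-methyl-2-oxo-1-[(3R,6E)-3,7,11-trimethyldodeca-1,6,10-trien-3-yl]cyclohex-3-ene-1-carboxylic acid | COC(=O)[C@@H]1CC=C(C)C(=O)[C@@]1(C(=O)O)[C@@](C)(C=C)CC/C=C(\C)CCC=C(C)C | intermediate
12 | methyl (1R,6S)-4-methyl-5-oxo-6-[(3R,6E)-3,7,11-trimethyldodeca-1,6,10-trien-3-yl]cyclohex-3-ene-1-carboxylate | COC(=O)[C@@H]1CC=C(C)C(=O)[C@@H]1[C@@](C)(C=C)CC/C=C(\C)CCC=C(C)C | intermediate
13 | lithium (5R,6S)-5-(methoxycarbonyl)-2-methyl-6-[(3R,6E)-3,7,11-trimethyldodeca-1,6,10-trien-3-yl]cyclohex-1-en-1-olate | [Li+].COC(=O)[C@@H]1CCC(C)=C([O-])[C@@H]1[C@@](C)(C=C)CC/C=C(\C)CCC=C(C)C | intermediate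
14 | methyl (1R,2S)-4-methyl-3-[(trifluoromethanesulfonyl)oxy]-2-[(3R,6E)-3,7,11-trimethyldodeca-1,6,10-trien-3-yl]cyclohex-3-ene-1-carboxylate | COC(=O)[C@@H]1CCC(C)=C(OS(=O)(=O)C(F)(F)F)[C@@H]1[C@@](C)(C=C)CC/C=C(\C)CCC=C(C)C | intermediate
15 | methyl (1R,2S)-4-methyl-2-[(3R,6E)-3,7,11-trimethyldodeca-1,6,10-trien-3-yl]cyclohex-3-ene-1-carboxylate | COC(=O)[C@@H]1CCC(C)=C[C@@H]1[C@@](C)(C=C)CC/C=C(\C)CCC=C(C)C | intermediate
16 | methyl (1R,2S)-2-[(3S,6E)-1-(9-borabicyclo[3.3.1]nonan-9-yl)-3,7,11-trimethyldodeca-6,10-dien-3-yl]-4-methylcyclohex-3-ene-1-carboxylate | COC(=O)[C@@H]1CCC(C)=C[C@@H]1[C@@](C)(CCB2C3CCCC2CCC3)CC/C=C(\C)CCC=C(C)C | intermediate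
17 | methyl (1R,2S)-2-[(3R,6E)-1-hydroxy-3,7,11-trimethyldodeca-6,10-dien-3-yl]-4-methylcyclohex-3-ene-1-carboxylate | COC(=O)[C@@H]1CCC(C)=C[C@@H]1[C@@](C)(CCO)CC/C=C(\C)CCC=C(C)C | intermediate
18 | methyl (1R,2S)-4-methyl-2-[(3R,6E)-3,7,11-trimethyl-1-(tosyloxy)dodeca-6,10-dien-3-yl]cyclohex-3-ene-1-carboxylate | COC(=O)[C@@H]1CCC(C)=C[C@@H]1[C@@](C)(CCOS(=O)(=O)c1ccc(C)cc1)CC/C=C(\C)CCC=C(C)C | intermediate
19 | bromo[(2R)-2-methylbut-3-en-1-yl]magnesium | Br[Mg]C[C@H](C)C=C | intermediate
20 | methyl (1R,2S)-4-methyl-2-[(3S,7S,10E)-3,7,11,15-tetramethylhexadeca-1,10,14-trien-7-yl]cyclohex-3-ene-1-carboxylate | COC(=O)[C@@H]1CCC(C)=C[C@@H]1[C@@](C)(CCC[C@H](C)C=C)CC/C=C(\C)CCC=C(C)C | intermediate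
21 | (1R,2S)-4-methyl-2-[(3S,7S,10E)-3,7,11,15-tetramethylhexadeca-1,10,14-trien-7-yl]cyclohex-3-ene-1-carboxylic acid | OC(=O)[C@@H]1CCC(C)=C[C@@H]1[C@@](C)(CCC[C@H](C)C=C)CC/C=C(\C)CCC=C(C)C | intermediate
22 | 1,3-dioxo-1,3-dihydro-2H-isoindol-2-yl (1R,2S)-4-methyl-2-[(3S,7S,10E)-3,7,11,15-tetramethylhexadeca-1,10,14-trien-7-yl]cyclohex-3-ene-1-carboxylate | O=C(ON1C(=O)c2ccccc2C1=O)[C@@H]1CCC(C)=C[C@@H]1[C@@](C)(CCC[C@H](C)C=C)CC/C=C(\C)CCC=C(C)C | intermediate
23 | (3S,4S)-1-methyl-4-(prop-1-en-2-yl)-3-[(3S,7S,10E)-3,7,11,15-tetramethylhexadeca-1,10,14-trien-7-yl]cyclohex-1-ene | C=C[C@@H](C)CCC[C@@](C)(CC/C=C(\C)CCC=C(C)C)[C@H]1C=C(C)CC[C@@H]1C(=C)C | target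

**Step count and risks**
Total step count: 12. Longest linear sequence: 11 steps (step 1, then steps 3 to 12).

Steps most likely to fail:

Step 5. The [3,3] shift joins two fully substituted carbons and may be slower than thermal decomposition of the polyene. The chair preference, or the kinetic ketonisation at C3, may also be incomplete, which would erode the relationship between C3 and the quaternary carbon. The fallback sets out from 8 (with 9) and comes back at 12. Mitsunobu O-alkylation of the enolised keto ester 8 with 9 (PPh3, DIAD, THF, 0 °C) should give the farnesyl dienyl ether dimethyl (1R)-4-methyl-3-{[(2Z,6E)-3,7,11-trimethyldodeca-2,6,10-trien-1-yl]oxy}cyclohexa-2,4-diene-1,2-dicarboxylate F1. As an allyl vinyl ether it should undergo the Claisen rearrangement already in toluene at 100 °C, with the same facial and chair arguments, to the α-quaternary keto diester dimethyl (1R,2S)-4-methyl-3-oxo-2-[(3R,6E)-3,7,11-trimethyldodeca-1,6,10-trien-3-yl]cyclohex-4-ene-1,2-dicarboxylate F2. Krapcho dealkoxycarbonylation (LiCl, wet DMSO, 130 °C) removes the activated ester, and protonation of the enolate on cold acidic work-up gives 12.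

Step 3. Under the strong cationic Lewis acid the silyl dienol ether may add in an open-chain Mukaiyama–Michael manner or lose its silyl group before cycloaddition, and shielding of one dienophile face may be insufficient. The fallback sets out from 1 and comes back at 7. Enol acetylation of 1 (isopropenyl acetate, TsOH cat., 90 °C) gives the less nucleophilic diene (1E)-2-methylbuta-1,3-dien-1-yl acetate F3. The dienophile is changed to the chelating imide methyl (2E)-4-oxo-4-(2-oxo-1,3-oxazolidin-3-yl)but-2-enoate F4, made from commercial methyl (2E)-4-chloro-4-oxobut-2-enoate and 1,3-oxazolidin-2-one with Et3N. The copper bis(oxazoline) complex Cu(SbF6)2·(S,S)-2,2′-isopropylidenebis(4-tert-butyl-2-oxazoline) (10 mol%, CH2Cl2, −20 °C) should catalyse the Diels–Alder reaction through the two-point-bound dienophile to the acetoxy imide methyl (1R,5S,6S)-5-(acetyloxy)-4-methyl-6-[(2-oxo-1,3-oxazolidin-3-yl)carbonyl]cyclohex-3-ene-1-carboxylate F5; either orientation of the diene leads to the same diester after the next operation. Mg(OMe)2 in MeOH at 0 °C exchanges the imide for the methyl ester and removes the acetate, which gives 7.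

Step 12. The secondary ring radical may cyclise onto the trisubstituted alkene of the neighbouring chain before nickel captures it, or the C–C bond formation may be less trans-selective than expected. The fallback sets out from 21 and comes back at 23. MeLi (2.2 equiv, THF, −78 → 0 °C) converts the acid into the cis methyl ketone 1-[(1R,2S)-4-methyl-2-[(3S,7S,10E)-3,7,11,15-tetramethylhexadeca-1,10,14-trien-7-yl]cyclohex-3-en-1-yl]ethan-1-one F6. NaOMe in MeOH (20 °C) equilibrates the centre next to the ketone to the trans ketone 1-[(1S,2S)-4-methyl-2-[(3S,7S,10E)-3,7,11,15-tetramethylhexadeca-1,10,14-trien-7-yl]cyclohex-3-en-1-yl]ethan-1-one F7; the cis epimer is separated and resubmitted. Wittig methylenation (Ph3PCH3Br, KOt-Bu, THF, 0 → 20 °C) of F7 gives 23.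

**Further compounds**
F1 | step 5 | dimethyl (1R)-4-methyl-3-{[(2Z,6E)-3,7,11-trimethyldodeca-2,6,10-trien-1-yl]oxy}cyclohexa-2,4-diene-1,2-dicarboxylate | COC(=O)[C@@H]1CC=C(C)C(OC/C=C(/C)CC/C=C(\C)CCC=C(C)C)=C1C(=O)OC
F2 | step 5 | dimethyl (1R,2S)-4-methyl-3-oxo-2-[(3R,6E)-3,7,11-trimethyldodeca-1,6,10-trien-3-yl]cyclohex-4-ene-1,2-dicarboxylate | COC(=O)[C@@H]1CC=C(C)C(=O)[C@@]1(C(=O)OC)[C@@](C)(C=C)CC/C=C(\C)CCC=C(C)C
F3 | step 3 | (1E)-2-methylbuta-1,3-dien-1-yl acetate | C=C/C(C)=C/OC(C)=O
F4 | step 3 | methyl (2E)-4-oxo-4-(2-oxo-1,3-oxazolidin-3-yl)but-2-enoate | COC(=O)/C=C/C(=O)N1CCOC1=O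
F5 | step 3 | methyl (1R,5S,6S)-5-(acetyloxy)-4-methyl-6-[(2-oxo-1,3-oxazolidin-3-yl)carbonyl]cyclohex-3-ene-1-carboxylate | COC(=O)[C@@H]1CC=C(C)[C@@H](OC(C)=O)[C@H]1C(=O)N1CCOC1=O
F6 | step 12 | 1-[(1R,2S)-4-methyl-2-[(3S,7S,10E)-3,7,11,15-tetramethylhexadeca-1,10,14-trien-7-yl]cyclohex-3-en-1-yl]ethan-1-one | CC(=O)[C@@H]1CCC(C)=C[C@@H]1[C@@](C)(CCC[C@H](C)C=C)CC/C=C(\C)CCC=C(C)C
F7 | step 12 | 1-[(1S,2S)-4-methyl-2-[(3S,7S,10E)-3,7,11,15-tetramethylhexadeca-1,10,14-trien-7-yl]cyclohex-3-en-1-yl]ethan-1-one | CC(=O)[C@H]1CCC(C)=C[C@@H]1[C@@](C)(CCC[C@H](C)C=C)CC/C=C(\C)CCC=C(C)C
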